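**Conventions and assumption**

- Locants: each butenolide is O1–C2(=O)–C3=C4–C5 (primes for the second ring); the four-membered ring is C5–C6–C6'–C5'; the carbinol carbons are C1''.
- Assumption for step 2: the lipase acetylates the (R)-alcohol faster (sp2 ring as the large group, propyl as the medium one), so the (S)-alcohol is the one recovered.

## Analysis of the target

The target is a cyclobutane (C5–C6–C6'–C5') whose adjacent carbons C5 and C5' are each the spiro carbon of a 4-bromo-2(5H)-furanone, while C6 and C6' carry only H and Br. C5 and C5' are both S with the lactone oxygens on opposite faces. C6 and C6' are both R, so the two bromines are trans, each cis to C4 of the neighbouring lactone and trans to its ring oxygen. The core is therefore chiral and C2-symmetric. The two 1-acetoxybutyl groups at C3 and C3' are constitutionally the same but S on one ring and R on the other, which removes the symmetry and leaves a single enantiomer fixed by the core. Sensitive groups are the two 4-bromobutenolides (vinylogous acyl bromides, open to addition–elimination), the vicinal dibromide (reductive or basic elimination), the lactones and the two acetates on carbons next to an enoate. The difficulties are the two vicinal quaternary spiro centres on a four-membered ring, the relation of C6/C6' to C5/C5', and two remote, like carbinols of opposite configuration. The strategy rests on the fact that C6 and C6' bear no carbon substituent. The four-membered ring can therefore be read as a thiolane with sulfur between C6 and C6', so that the crowded C5–C5' bond and its trans spiro centres are made in a five-membered ring and the ring is then contracted by deleting sulfur.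

## Retrosynthetic reasoning

**24 ⇐ 23 ⇐ 22.** The two acetates differ only in configuration. Because the (S,S)-diol 22 is C2-symmetric, its two hydroxyls are homotopic. Acetylating either one gives the same mono-acetate 23, and inverting the remaining carbinol by Mitsunobu acetoxylation gives 24. The statistical event is thus placed on a clean, recyclable acylation, and the inversion can be driven to completion.

**22 ⇐ 21 ⇐ 19 ⇐ 18.** The C–Br bonds are cut next. The C4 and C4' bromines go back to the enoate C–H bonds of 19 (addition of bromine, then loss of HBr). The C6/C6' bromines go back to the C6=C6' double bond of cyclobutene 18 by anti addition. The silyl ethers are kept through both brominations because they neither participate nor ionise, and they are removed with acid to give 22.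

**18 ⇐ 16 ⇐ 14 (key disconnection).** The C6=C6' bond is opened by putting a sulfonyl bridge between C6 and C6'. Forward, the base-induced Ramberg–Bäcklund reaction of an α-chloro thiolane 1,1-dioxide passes through episulfone 15 and leaves the cyclobutene. C5 and C5' are spectators, so no strained ring has to be closed at a quaternary carbon. One correction is needed here. In a bis-lactone the carbanions next to sulfur would have a carboxylate oxygen in the beta position, and ring opening to a vinyl sulfone would outrun the slow 1,3-closure of a five-membered sulfone. The rearrangement is therefore run on 14, in which both lactone carbonyls are carried as methyl acetals. The beta-oxygens are then alkoxide-type leaving groups, and 16 is returned to the lactone level (18) directly afterwards.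

**14 ⇐ 12 ⇐ 10.** The acetals come from the bis-lactone 12 by hydride reduction to the lactols and acetalisation. Compound 12 comes from thiolane 10 by α-chlorination of the sulfide (through 11) and oxidation at sulfur. These steps are done at the lactone stage, where the enoate double bonds are inert to chlorinating agent and peracid.

**10 ⇐ 7 + 8.** Cutting C5–C6 and C5'–C6' reveals a (3+2) cycloaddition of the parent thiocarbonyl ylide 9, released from 8, to the central double bond of the (E)-bifuranylidene 7. That bond is the only one activated from both ends. Suprafacial addition turns the E geometry into the trans relation of O1 and O1'. The (S,S) side chains make the two core enantiomers diastereomers, which are separated here.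

**7 ⇐ 6 ⇐ 5 + 5.** The C5=C5' bond is cut to two molecules of 5. Forward, oxidative coupling of two dienolates at C5 (the only free terminus of each) gives 6, and dehydrogenation gives 7. The C5/C5' configurations of 6 are irrelevant.

**5 ⇐ 4 ⇐ 3 ⇐ 1 + 2.** The C3–C1'' bond is a Morita–Baylis–Hillman bond between furanone 1 and butanal 2. The racemic adduct 3 is resolved enzymatically to the (S)-alcohol 4 and silylated to 5.

## Alternatives that were turned down

**Alternative 1: double bromo-aldol and lactonisation.**
- Disconnection: C3–C1'', C4–Br and O1–C2 in both rings, back to the cyclobutanediol bis(propiolate) A1 and two molecules of 2.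
- Forward key step: MgBr2·OEt2 (or TiBr4) adds bromide to the ynoate β-carbons, the bromo-allenolates add to 2, and the tertiary hydroxyls lactonise to diol A2.
- For: side chains, C4–Br and both lactones arrive in one operation. On the vinyl bromides it is stronger than the chosen route, which has to brominate a hindered enoate late.
- Against: both carbinols form without control, yet A2 needs one S and one R on a chiral core, so at best the statistical share is obtained. Lactonisation needs one alkene geometry of the bromo-acrylate. A1 holds two tertiary alkoxides beta to C–Br bonds on a strained ring under Lewis-acidic halide, which invites fragmentation. A1 already contains all four ring stereocentres, so the core problem is only moved.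
- Comparison: the chosen route is longer, but every stereocentre has a defined origin.

**Alternative 2: double Baeyer–Villiger insertion.**
- Disconnection: C5–O1 and O1–C2 in both rings, back to the dispiro bis(3-ethoxycyclobutenone) A3.
- Forward key step: a peracid inserts oxygen with migration of the quaternary carbon, with retention, to give the bis(4-ethoxybutenolide) A4.
- For: retention would carry C–C stereochemistry into the spiro C–O bonds. The tetronate-to-bromide exchange that follows is reliable, which again beats the late enoate bromination of the chosen route.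
- Against: a vinylogous ester carbonyl is a poor partner for peracid, while the strained C6=C6' bond and the enol ethers are good ones (epoxidation). Ethoxy must still be exchanged for bromine in the presence of two acetates, and bromine must still be added to the cyclobutene. A3, with three four-membered rings around two vicinal quaternary carbons, is harder to reach than the target.
- Comparison: the chosen route keeps all difficult bond formation in five-membered rings.

**Alternative 3: allenoic acid bromolactonisation.**
- Disconnection: C5–O1 and C4–Br in both rings, back to the bis(allenoic acid) A5.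
- Forward key step: CuBr2 (or N-bromosuccinimide) delivers bromine to the central allene carbons and each carboxyl closes onto C5 or C5', giving A6.
- For: halolactonisation of allenoic acids is a dependable route to 4-bromobutenolides, and A6 already carries the S and R side chains. On both points it is stronger than the chosen route.
- Against: C5 and C5' would be set in two separate events by relay from two allene axes, each of which must be made in one sense. A5 is a 1,2-bis(vinylidene)cyclobutane with allylic C–Br bonds, a strained conjugated bis-allene prone to cyclisation and ionisation. Nothing enforces the trans relation of the two lactones.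
- Comparison: the chosen strategy makes both spiro centres in one stereospecific cycloaddition to an alkene of defined geometry and does not touch them again.

Key step: step 9

## Route

Step 1
Reactants: 1 furan-2(5H)-one; 2 butanal
Product: 3 rac-3-(1-hydroxybutyl)furan-2(5H)-one
Conditions: PBu3 (0.2 equiv), PhOH (0.2 equiv), THF, 0 °C to rt, slow addition of 2
Reagents that add atoms: none
Why: Morita–Baylis–Hillman reaction: the phosphine adds to C4, the enolate carbon C3 adds to the aldehyde, and proton transfer with loss of phosphine restores C3=C4; the weakly basic phosphine limits self-aldol of 2, and the carbinol is racemic.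

Step 2
Reactants: 3 rac-3-(1-hydroxybutyl)furan-2(5H)-one
Product: 4 3-[(1S)-1-hydroxybutyl]furan-2(5H)-one
Conditions: Burkholderia cepacia lipase (immobilised), vinyl acetate, t-BuOMe, 30 °C, run past half conversion
Reagents that add atoms: none
Why: Lipase-mediated kinetic resolution by irreversible transesterification; the (R)-alcohol is acylated and the slower (S)-alcohol is recovered, its purity rising with conversion.

Step 3
Reactants: 4 3-[(1S)-1-hydroxybutyl]furan-2(5H)-one
Product: 5 3-[(1S)-1-(tert-butyldimethylsilyloxy)butyl]furan-2(5H)-one
Conditions: TBSCl, imidazole, DMF, rt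
Reagents that add atoms: tert-butyldimethylsilyl chloride, CC(C)(C)[Si](C)(C)Cl
Why: Standard silylation of a secondary alcohol; the ether is inert to the bases, oxidants and bromine used later and is removed by acid at the end.

Step 4
Reactants: 5 3-[(1S)-1-(tert-butyldimethylsilyloxy)butyl]furan-2(5H)-one; 5 3-[(1S)-1-(tert-butyldimethylsilyloxy)butyl]furan-2(5H)-one (second molecule)
Product: 6 4,4'-bis[(1S)-1-(tert-butyldimethylsilyloxy)butyl]-[2,2'-bifuran]-5,5'(2H,2'H)-dione (C5–C5' linked bibutenolide, mixture of epimers at C5 and C5')
Conditions: LiN(i-Pr)2 (1.05 equiv per molecule of 5), THF, −78 °C; CuCl2 (1.1 equiv per molecule of 5), DMF, −78 to 0 °C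
Reagents that add atoms: none
Why: Oxidative homocoupling of a lithium enolate, two molecules of 5 giving one of 6 with loss of one hydrogen from each: deprotonation at C5 and one-electron oxidation by CuCl2 give a radical that dimerises at C5, the only unsubstituted terminus of the dienolate; the new centres are uncontrolled and are erased in step 5.

Step 5
Reactants: 6 C5–C5' linked bibutenolide
Product: 7 (E)-4,4'-bis[(1S)-1-(tert-butyldimethylsilyloxy)butyl]-[2,2'-bifuranylidene]-5,5'-dione
Conditions: I2 (1.1 equiv), DBU (2.5 equiv), CH2Cl2, 0 °C to rt; then I2 (cat.), daylight, rt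
Reagents that add atoms: none
Why: Dehydrogenation by iodination at C5 and base-induced loss of HI across C5–C5'; iodine and light equilibrate the geometry to the E isomer, which avoids the clash of H4 with H4' and of O1 with O1'.

Step 6
Reactants: 7 (E)-bifuranylidene; 8 chloromethyl (trimethylsilyl)methyl sulfide
Product: 10 (5S,5'S)-dispiro thiolane (tetrahydrothiophene whose C3 and C4 are C5 and C5' of two 3-[(1S)-1-(tert-butyldimethylsilyloxy)butyl]furan-2(5H)-one rings, lactone oxygens trans), via thiocarbonyl ylide 9 (not isolated)
Conditions: CsF, MeCN, rt, slow addition of 8; chromatographic separation of the two core diastereomers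
Reagents that add atoms: none
Why: 1,3-Dipolar cycloaddition of the nucleophilic parent thiocarbonyl ylide (fluoride-induced 1,3-elimination from 8) to the central alkene, the only one activated from both ends; suprafacial addition converts the E geometry into the trans relation of O1 and O1', and since the faces differ only through the remote carbinols both core isomers are expected and 10 is separated.

Step 7
Reactants: 10 (5S,5'S)-dispiro thiolane
Product: 12 dispiro α-chlorothiolane 1,1-dioxide bis-lactone (either epimer at the chlorinated carbon), via alpha-chloro sulfide 11 (not isolated)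
Conditions: N-chlorosuccinimide (1.05 equiv), CH2Cl2, 0 °C to rt; filter; 3-chloroperbenzoic acid (2.3 equiv), NaHCO3, CH2Cl2, 0 °C to rt
Reagents that add atoms: N-chlorosuccinimide, O=C1CCC(=O)N1Cl; 3-chloroperbenzoic acid, OOC(=O)c1cccc(Cl)c1
Why: Chlorination of the sulfide through the chlorosulfonium salt and thionium ion (Pummerer-type) at one of the two equivalent CH2 groups, then oxidation at sulfur to the stable α-chloro sulfone; the enoate double bonds are inert to both reagents.

Step 8
Reactants: 12 dispiro α-chlorothiolane 1,1-dioxide bis-lactone
Product: 14 dispiro α-chlorothiolane 1,1-dioxide in which both lactone carbonyls are CH(OCH3) (bis-lactol methyl ether, mixture at the acetal and chlorinated carbons), via bis-lactol 13 (not isolated)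
Conditions: i-Bu2AlH (2.4 equiv), CH2Cl2, −78 °C; aq. KNaC4H4O6; then MeOH, PPTS (cat.), 3 Å sieves, rt
Reagents that add atoms: methanol, CO
Why: Partial reduction of lactones to lactols and acid-catalysed acetalisation through the allyl-stabilised oxocarbenium ion; this turns O1 and O1' from carboxylate-type into alkoxide-type leaving groups before any carbanion is made next to sulfur, and the lactols cannot aromatise because C5 is quaternary.

Step 9
Reactants: 14 bis-lactol methyl ether α-chloro sulfone
Product: 16 dispiro cyclobutene bis(2-methoxy-2,5-dihydrofuran), (S,S) silyl ethers, via episulfone 15 (not isolated)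
Conditions: KOC(CH3)3 (3 equiv), THF, −78 to −20 °C, then 0 °C briefly; cold work-up
Reagents that add atoms: none
Why: Ramberg–Bäcklund rearrangement of an α-chloro sulfone: KOC(CH3)3 removes a proton from C6', the CH2 next to sulfur, and the carbanion displaces chloride from C6 in a 1,3-elimination that forms the C6–C6' bond and episulfone 15. This closure is 3-exo-tet for the thiirane dioxide and at the same time 4-exo-tet for the carbocycle; cheletropic loss of SO2 from 15 then leaves the C6=C6' bond of 16. The closest known reaction type is the contraction of α-halo thiolane 1,1-dioxides with quaternary 3- and 4-carbons to cyclobutenes by a hindered alkoxide. No stereocentre is created and C5 and C5' are not touched, so the trans relation from step 6 is kept; both epimers at the chlorinated carbon converge because that centre epimerises through its own carbanion and ends sp2. The step needs 1,3-closure to win over beta-elimination of the ring oxygen from the carbanions next to sulfur; with lactones the leaving group would be a carboxylate and ring opening to a vinyl sulfone would be expected, which is why O1 and O1' are acetal oxygens in 14, the situation in which this rearrangement is known to tolerate a beta-oxygen. No other acidic C–H is present, and the temperature is held at or below 0 °C because the two donor oxygens on the ring carbons of 16 lower the barrier to electrocyclic ring opening.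

Step 10
Reactants: 16 dispiro cyclobutene bis(2-methoxy-2,5-dihydrofuran)
Product: 18 dispiro cyclobutene bis(butenolide), (S,S) silyl ethers, via cyclobutene bis-lactol 17 (not isolated)
Conditions: PPTS, acetone/H2O, 0 °C; then DMP (1,1,1-triacetoxy-1,2-benziodoxol-3-one), NaHCO3, CH2Cl2, 0 °C
Reagents that add atoms: water, O
Why: Hydrolysis of the allylic acetals and oxidation of the lactols to lactones under buffered, non-basic conditions that leave the cyclobutene and silyl ethers alone; with acyloxy in place of alkoxy on the ring carbons the cyclobutene should no longer be prone to ring opening.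

Step 11
Reactants: 18 dispiro cyclobutene bis(butenolide)
Product: 19 (5S,5'S,6R,6'R)-6,6'-dibromo dispiro cyclobutane bis(butenolide), (S,S) silyl ethers
Conditions: Br2 (1.05 equiv), CH2Cl2, −78 °C, dark
Reagents that add atoms: bromine, BrBr
Why: Electrophilic anti addition to the strained cis-alkene, which reacts far faster than the enoates; the two faces are equivalent by symmetry, and bromide should open the bromonium ion at the carbon where it enters anti to the neighbouring C5–O1 bond, away from the lactone oxygen lone pairs and with opposed C–Br and C–O dipoles, which puts each bromine cis to C4.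

Step 12
Reactants: 19 6,6'-dibromide
Product: 21 (5S,5'S,6R,6'R)-4,4',6,6'-tetrabromo dispiro bis(butenolide), (S,S) silyl ethers, via hexabromide 20 (not isolated)
Conditions: Br2 (4 equiv), NaHCO3 (solid), CHCl3, dark, rt; evaporate; Et3N (3 equiv), CH2Cl2, 0 °C to rt
Reagents that add atoms: bromine, BrBr
Why: Addition of bromine to the α-substituted enoates followed by dehydrobromination; C3 has no hydrogen, so HBr is lost from H4 and the α-bromine (syn, which a five-membered ring allows), as in the conversion of α-alkyl-α,β-dibromo esters into β-bromo-α-alkyl acrylates, and the bulky silyloxy group disfavours the planar exocyclic alternative.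

Step 13
Reactants: 21 tetrabromide bis(silyl ether)
Product: 22 (S,S)-diol, C2-symmetric
Conditions: HF (48% aq.), MeCN, 0 °C to rt
Reagents that add atoms: none
Why: Acidic desilylation; amine-free, non-basic fluoride avoids addition–elimination at the vinylogous acyl bromides and elimination of the ring dibromide.

Step 14
Reactants: 22 (S,S)-diol
Product: 23 mono-acetate with (1''S)-acetoxy on one ring and (1''S)-hydroxy on the other
Conditions: Ac2O (0.9 equiv), Sc(OTf)3 (2 mol %), MeCN, −20 °C; separation, recovered 22 recycled
Reagents that add atoms: acetic anhydride, CC(=O)OC(C)=O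
Why: Lewis-acid-catalysed acylation without a nucleophilic amine; the two hydroxyls are homotopic, so either one gives the same mono-acetate with retention, and the statistical distribution is handled by separation and recycling.

Step 15
Reactants: 23 mono-acetate
Product: 24 target, (5S,5'S,6R,6'R) with (1''S)- and (1''R)-acetoxybutyl groups
Conditions: PPh3 and DIAD premixed in THF at 0 °C, then AcOH and 23, 0 °C to rt
Reagents that add atoms: acetic acid, CC(O)=O
Why: Mitsunobu reaction: the remaining (S)-carbinol is activated as its alkoxyphosphonium salt and displaced by acetate with inversion to the (R)-acetate; the electron-poor alkene disfavours ionisation, and C4 is fully substituted, which blocks the allylic-transposition pathway.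

## Compound list

1 | furan-2(5H)-one | O=C1OCC=C1 | starting material
2 | butanal | CCCC=O | starting material
3 | rac-3-(1-hydroxybutyl)furan-2(5H)-one | CCCC(O)C1=CCOC1=O | intermediate
4 | 3-[(1S)-1-hydroxybutyl]furan-2(5H)-one | CCC[C@H](O)C1=CCOC1=O | intermediate
5 | 3-[(1S)-1-(tert-butyldimethylsilyloxy)butyl]furan-2(5H)-one | CCC[C@H](O[Si](C)(C)C(C)(C)C)C1=CCOC1=O | intermediate
6 | C5–C5' linked bibutenolide, (S,S) silyl ethers, epimers at C5/C5' | CCC[C@H](O[Si](C)(C)C(C)(C)C)C1=CC(OC1=O)C1OC(=O)C([C@H](CCC)O[Si](C)(C)C(C)(C)C)=C1 | intermediate
7 | (E)-bifuranylidene dione, (S,S) silyl ethers | CCC[C@H](O[Si](C)(C)C(C)(C)C)C1=C/C(=C2/C=C([C@H](CCC)O[Si](C)(C)C(C)(C)C)C(=O)O2)OC1=O | intermediate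
8 | chloromethyl (trimethylsilyl)methyl sulfide | ClCSC[Si](C)(C)C | starting material
9 | thioformaldehyde S-methylide (thiocarbonyl ylide) | C=[S+][CH2-] | intermediate
10 | (5S,5'S)-dispiro thiolane bis(butenolide), (S,S) silyl ethers | CCC[C@H](O[Si](C)(C)C(C)(C)C)C1=C[C@@]2(OC1=O)CSC[C@@]21OC(=O)C([C@H](CCC)O[Si](C)(C)C(C)(C)C)=C1 | intermediate
11 | α-chloro sulfide of 10 (either epimer at CHCl) | CCC[C@H](O[Si](C)(C)C(C)(C)C)C1=C[C@@]2(OC1=O)C(Cl)SC[C@@]21OC(=O)C([C@H](CCC)O[Si](C)(C)C(C)(C)C)=C1 | intermediate
12 | dispiro α-chlorothiolane 1,1-dioxide bis-lactone (either epimer at CHCl) | CCC[C@H](O[Si](C)(C)C(C)(C)C)C1=C[C@@]2(OC1=O)C(Cl)S(=O)(=O)C[C@@]21OC(=O)C([C@H](CCC)O[Si](C)(C)C(C)(C)C)=C1 | intermediate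
13 | bis-lactol of 12 | CCC[C@H](O[Si](C)(C)C(C)(C)C)C1=C[C@@]2(OC1O)C(Cl)S(=O)(=O)C[C@@]21OC(O)C([C@H](CCC)O[Si](C)(C)C(C)(C)C)=C1 | intermediate
14 | bis-lactol methyl ether of 12 | CCC[C@H](O[Si](C)(C)C(C)(C)C)C1=C[C@@]2(OC1OC)C(Cl)S(=O)(=O)C[C@@]21OC(OC)C([C@H](CCC)O[Si](C)(C)C(C)(C)C)=C1 | intermediate
15 | dispiro episulfone (5-thiabicyclo[2.1.0]pentane 5,5-dioxide core) | CCC[C@H](O[Si](C)(C)C(C)(C)C)C1=C[C@@]2(OC1OC)C3C([C@@]21OC(OC)C([C@H](CCC)O[Si](C)(C)C(C)(C)C)=C1)S3(=O)=O | intermediate
16 | dispiro cyclobutene bis(2-methoxy-2,5-dihydrofuran), (S,S) silyl ethers | CCC[C@H](O[Si](C)(C)C(C)(C)C)C1=C[C@@]2(OC1OC)C=C[C@@]21OC(OC)C([C@H](CCC)O[Si](C)(C)C(C)(C)C)=C1 | intermediate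
17 | dispiro cyclobutene bis-lactol | CCC[C@H](O[Si](C)(C)C(C)(C)C)C1=C[C@@]2(OC1O)C=C[C@@]21OC(O)C([C@H](CCC)O[Si](C)(C)C(C)(C)C)=C1 | intermediate
18 | dispiro cyclobutene bis(butenolide), (S,S) silyl ethers | CCC[C@H](O[Si](C)(C)C(C)(C)C)C1=C[C@@]2(OC1=O)C=C[C@@]21OC(=O)C([C@H](CCC)O[Si](C)(C)C(C)(C)C)=C1 | intermediate
19 | (5S,5'S,6R,6'R)-6,6'-dibromide, (S,S) silyl ethers | CCC[C@H](O[Si](C)(C)C(C)(C)C)C1=C[C@@]2(OC1=O)[C@@H](Br)[C@H](Br)[C@@]21OC(=O)C([C@H](CCC)O[Si](C)(C)C(C)(C)C)=C1 | intermediate
20 | hexabromide (3,4,3',4',6,6'), mixture at C3/C4 | CCC[C@H](O[Si](C)(C)C(C)(C)C)C1(Br)C(Br)[C@@]2(OC1=O)[C@@H](Br)[C@H](Br)[C@@]21OC(=O)C(Br)([C@H](CCC)O[Si](C)(C)C(C)(C)C)C1Br | intermediate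
21 | 4,4',6,6'-tetrabromide, (S,S) silyl ethers | CCC[C@H](O[Si](C)(C)C(C)(C)C)C1=C(Br)[C@@]2(OC1=O)[C@@H](Br)[C@H](Br)[C@@]21OC(=O)C([C@H](CCC)O[Si](C)(C)C(C)(C)C)=C1Br | intermediate
22 | (S,S)-diol | CCC[C@H](O)C1=C(Br)[C@@]2(OC1=O)[C@@H](Br)[C@H](Br)[C@@]21OC(=O)C([C@H](CCC)O)=C1Br | intermediate
23 | (S)-acetate (S)-alcohol | CCC[C@H](OC(C)=O)C1=C(Br)[C@@]2(OC1=O)[C@@H](Br)[C@H](Br)[C@@]21OC(=O)C([C@H](CCC)O)=C1Br | intermediate
24 | CNP0266230.1 | CCC[C@H](OC(C)=O)C1=C(Br)[C@@]2(OC1=O)[C@@H](Br)[C@H](Br)[C@@]21OC(=O)C([C@@H](CCC)OC(C)=O)=C1Br | target

## Step count and least certain steps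

Total: 15 steps. Longest linear sequence: 15 steps (1 and 2 to 24).

**Step 9 (key step).**
- What may go wrong: beta-elimination of the acetal oxygen from the carbanion next to sulfur may compete with the slow 1,3-closure of a five-membered sulfone, and the dialkoxy cyclobutene may undergo thermal ring opening before it is oxidised.
- Fallback: setting out from 7, a [2+2] photocycloaddition with (Z)-1,2-dichloroethene (hν, λ > 350 nm, CH2Cl2) at the central alkene should give the dichlorocyclobutane F1. Zinc dust in ethanol then removes both chlorines and returns to the route at 18. No carbanion is formed next to the spiro carbons. The price is that the excited state can isomerise and close stepwise, so trans/cis and core isomers would have to be separated at 18.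

**Step 6.**
- What may go wrong: the ylide may add to an enoate double bond instead of the central one, or add stepwise through a zwitterion with loss of the E-to-trans transfer. Little facial selectivity is expected, so half of the material is in the wrong core series.
- Fallback: setting out from 6, double deprotonation (LiN(i-Pr)2, 2.2 equiv, THF, −78 °C) and reaction with bis(chloromethyl) sulfide should alkylate C5 to give the chloromethylthiomethyl lactone F2. Its remaining dienolate then closes the thiolane by 5-exo-tet alkylation at C5', returning to the route at 10 after separation from the cis and core isomers.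

**Step 11.**
- What may go wrong: the bromonium ion may be opened at the carbon beside the lactone oxygen on the attack face, giving the other trans-dibromide.
- Fallback: that isomer, F3, formed from 18, is not discarded. Warming it with LiBr (cat.) in MeCN should bring about the 1,2-dibromide (dyotropic) rearrangement, in which both bromines change places with inversion at C6 and C6'. This equilibrates F3 with 19 under thermodynamic control, and 19, with C–Br anti to C–O, should be favoured and is drained off by repeated separation.

**Step 12.**
- What may go wrong: addition of bromine to the hindered enoate may be sluggish, and HBr may be lost toward the side chain (removal of the carbinol hydrogen), which would erase the carbinol configuration.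
- Fallback: setting out from 19, PhSeBr should add anti with selenium at C3 and bromide at C4 to give the bis-adduct F4. Oxidation (H2O2, pyridine, CH2Cl2, 0 °C) gives the bis-selenoxide F5. Its syn elimination uses H4, which is cis to selenium, and selenoxides eliminate away from oxygen-bearing carbons, so the route is rejoined at 21.

**Step 15.**
- What may go wrong: the phosphine may attack a vinylogous acyl bromide or the ring dibromide, or displacement at the hindered carbinol may be slow and give elimination.
- Fallback: setting out from 23, oxidation with DMP gives the ketone F6. Corey–Bakshi–Shibata reduction ((S)-1-methyl-3,3-diphenyltetrahydro-1H,3H-pyrrolo[1,2-c][1,3,2]oxazaborole, catecholborane, toluene, −78 °C) should give the (R)-alcohol F7 under reagent control. Acetylation (Ac2O, Sc(OTf)3 cat.) returns to the route at 24.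

## Further compounds

F1 | step 9 | dispiro 6,6'-dichlorocyclobutane bis(butenolide), (S,S) silyl ethers | CCC[C@H](O[Si](C)(C)C(C)(C)C)C1=C[C@@]2(OC1=O)C(Cl)C(Cl)[C@@]21OC(=O)C([C@H](CCC)O[Si](C)(C)C(C)(C)C)=C1
F2 | step 6 | 5-(chloromethylthiomethyl) derivative of bibutenolide 6 | CCC[C@H](O[Si](C)(C)C(C)(C)C)C1=CC(CSCCl)(OC1=O)C1OC(=O)C([C@H](CCC)O[Si](C)(C)C(C)(C)C)=C1
F3 | step 11 | (5S,5'S,6S,6'S)-6,6'-dibromide, bromines cis to the lactone oxygens | CCC[C@H](O[Si](C)(C)C(C)(C)C)C1=C[C@@]2(OC1=O)[C@H](Br)[C@@H](Br)[C@@]21OC(=O)C([C@H](CCC)O[Si](C)(C)C(C)(C)C)=C1
F4 | step 12 | bis(3-phenylselanyl-4-bromo) adduct of 19 | CCC[C@H](O[Si](C)(C)C(C)(C)C)C1([Se]c3ccccc3)C(Br)[C@@]2(OC1=O)[C@@H](Br)[C@H](Br)[C@@]21OC(=O)C([Se]c3ccccc3)([C@H](CCC)O[Si](C)(C)C(C)(C)C)C1Br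
F5 | step 12 | bis-selenoxide of F4 | CCC[C@H](O[Si](C)(C)C(C)(C)C)C1([Se](=O)c3ccccc3)C(Br)[C@@]2(OC1=O)[C@@H](Br)[C@H](Br)[C@@]21OC(=O)C([Se](=O)c3ccccc3)([C@H](CCC)O[Si](C)(C)C(C)(C)C)C1Br
F6 | step 15 | keto acetate (3'-butanoyl) | CCC[C@H](OC(C)=O)C1=C(Br)[C@@]2(OC1=O)[C@@H](Br)[C@H](Br)[C@@]21OC(=O)C(C(=O)CCC)=C1Br
F7 | step 15 | (S)-acetate (R)-alcohol | CCC[C@H](OC(C)=O)C1=C(Br)[C@@]2(OC1=O)[C@@H](Br)[C@H](Br)[C@@]21OC(=O)C([C@@H](CCC)O)=C1Br
A1 | alternative 1 | dimethyl 3,3'-(3,4-dibromo-1,2-dihydroxycyclobutane-1,2-diyl)dipropiolate | COC(=O)C#C[C@@]1(O)[C@@H](Br)[C@H](Br)[C@]1(O)C#CC(=O)OC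
A2 | alternative 1 | (S,R)-diol corresponding to the target | CCC[C@H](O)C1=C(Br)[C@@]2(OC1=O)[C@@H](Br)[C@H](Br)[C@@]21OC(=O)C([C@@H](CCC)O)=C1Br
A3 | alternative 2 | dispiro cyclobutene bis(3-ethoxycyclobutenone) | CCC[C@H](OC(C)=O)C1=C(OCC)[C@@]2(C1=O)C=C[C@@]21C(=O)C([C@@H](CCC)OC(C)=O)=C1OCC
A4 | alternative 2 | dispiro cyclobutene bis(4-ethoxybutenolide) | CCC[C@H](OC(C)=O)C1=C(OCC)[C@@]2(OC1=O)C=C[C@@]21OC(=O)C([C@@H](CCC)OC(C)=O)=C1OCC
A5 | alternative 3 | bis(allenoic acid) on a 3,4-dibromo-1,2-bis(vinylidene)cyclobutane (allene axes not encoded) | CCC[C@H](O[Si](C)(C)C(C)(C)C)C(C(=O)O)=C=C1[C@@H](Br)[C@H](Br)C1=C=C([C@@H](CCC)O[Si](C)(C)C(C)(C)C)C(=O)O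
A6 | alternative 3 | bis(silyl ether) of the target diol | CCC[C@H](O[Si](C)(C)C(C)(C)C)C1=C(Br)[C@@]2(OC1=O)[C@@H](Br)[C@H](Br)[C@@]21OC(=O)C([C@@H](CCC)O[Si](C)(C)C(C)(C)C)=C1Br
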